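## Analysis of the target

The target is (2R,3R)-3,5,7-trihydroxy-2-(4-hydroxy-3-methoxyphenyl)-6-(3-methylbut-2-enyl)chroman-4-one, a 6-prenylated dihydroflavonol. Ring A is a phloroglucinol-type arene with the prenyl group at C6, ring C is a 3-hydroxychroman-4-one, and ring B is a guaiacyl group on C2. The only stereocenters are C2 and C3; they are adjacent and trans, with aryl and hydroxyl both equatorial, which is the more stable arrangement. C2 is a benzylic ether carbon para to a phenol and can in principle be corrected late by reversible ring opening, whereas C3 has no such path and must be set directly in its absolute sense. The sensitive groups are the prenyl chain between two phenols (acid gives a chroman, oxidants give a chromene, hydrogenation is excluded), the alpha-hydroxy ketone (base and air lead to the flavonol) and four phenols. Two things make the synthesis hard: the oxygens at C5 and C8a are both ortho to C4a and must be told apart, since that choice decides 6- against 8-prenylation, and the C2–C3 unit must be built in one absolute sense without acid or hydrogenolysis. The strategy rests on C3: it is a carbinol carbon bonded to the C4 ketone, to an oxygen and to the benzylic C2, so it can begin as a carbene carbon next to the ketone and take its oxygen from an alcohol and C2 from an aldehyde in a single event. C3 is then the methyl carbon of a ring A acetophenone, whose regiochemistry can be settled beforehand.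

## Retrosynthetic reasoning

**18 back to 15 (unmasking only).** The last three operations cut only O–acetyl, O–silicon and O–benzyl bonds. The order is fixed by the prenyl group. The PMB ether of 15 is removed oxidatively while both phenols beside the prenyl chain are still silylated (16), because a free ortho-prenylphenol would be cyclised by the same oxidant. Buffered fluoride then frees the ring A phenols (17), and the ring B acetate goes last under near-neutral methanolysis, so that the base-sensitive 3-hydroxychromanone with a free 4'-phenol exists only at the very end.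

**15 back to 14 (O1–C2).** Ring C is opened at O1–C2 and not at C4–C4a or C2–C3. This cut leaves the carbon chain C4–C3–C2 intact and turns ring closure into a displacement at a benzylic carbinol by an ortho-acyl phenol, which runs under neutral conditions. The displacement inverts C2, so the open-chain phenol 14 must carry C3 as in the target and C2 in the opposite sense, which is the syn relation between the two oxygens.

**14 back to 13 (one silyl ether).** Only the oxygen destined to become O1 may be free at the closure. If the C5 oxygen were free as well, the 8-prenyl isomer could form. In 13 the future O1 therefore carries the smaller silyl group (TBS) and sits beside a ring hydrogen, while the C5 and C7 oxygens carry TIPS and sit beside the prenyl group. The forward step has to remove one aryl silyl ether out of three and leave an aryl acetate untouched.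

**13 back to 9, 10 and 11 (C3–O and C2–C3).** Both bonds at C3 are cut at once. C3 becomes the diazo carbon of 9, its oxygen comes from 4-methoxybenzyl alcohol 10, and C2 comes from the aldehyde carbon of vanillin acetate 11. Nothing else offers both stereocenters and the full C4–C3–C2 oxidation pattern in one step from fragments of this simplicity. The forward reaction must capture the carbenoid with the alcohol, trap the resulting ylide with the aldehyde before it collapses by proton shift, and do so syn and in one absolute sense under a chiral Brønsted acid. Silyl ethers are kept on the oxygens flanking the acyl group because they are poor donors toward the carbenoid. The acetate on 11 makes the aldehyde more electrophilic and later holds back ionisation at C2.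

**9 back to 7 (C3=N2).** The diazo group is introduced on the methyl carbon of acetophenone 7 by trifluoroacetylation to 8 and deacylative diazo transfer. This uses the acetyl group already present, so no formylation, oxidation, acid chloride or diazomethane is needed.

**7 back to 1 and 3 (ring A pattern).** The regiochemistry is settled mechanistically. In 2,4,6-trihydroxyacetophenone 1 the two ortho hydroxyls are equivalent, so bis-silylation gives one compound, 2. Its last hydroxyl is etherified with prenol 3 to give 4. Two consecutive [3,3] shifts then carry the prenyl group to the carbon para to that oxygen, which lies between the two TIPS ethers, and return the oxygen as a free phenol beside a ring hydrogen (6). Silylation with TBS gives 7. A symmetric ring A phenol made by direct silylation of a C-prenylated triol was not used: there the unhindered hydroxyl would react first, the opposite of what is needed.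

## Alternatives that were turned down

**Alternative 1: epoxidation of a 2-aryl-2H-chromene.** The C3–O and C4–O bonds are traced back to the C3=C4 alkene of an enantioenriched chromene A2 whose C2 is already disposed as in the target. Forward, a chiral (salen)MnCl complex would epoxidise the alkene on the face away from the C2 aryl group and give the 2,3-trans epoxide A1.
- For it: cis-disubstituted, aryl-conjugated chromene alkenes are the best substrate class for this catalyst family, and C2 needs no inversion. On maturity of the key reaction this route is stronger than the chosen one.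
- Against it: the prenyl alkene is a second electron-rich trisubstituted olefin and would compete for the oxidant. The 5,7-dioxygenated epoxide ionises easily at C4. A 2-aryl-2H-chromene can lose its C2 configuration by reversible electrocyclic ring opening. After the key step the epoxide still has to be opened at C4 and the benzylic alcohol oxidised beside a free C3 carbinol. The acetal protecting groups need acid at the end, next to the prenyl group.
- Comparison: the chosen route delivers C4 as the ketone and C3 as the carbinol in the key step itself, and sets both centers from achiral fragments.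

**Alternative 2: Friedel–Crafts closure onto a symmetric ring A.** The C4–C4a bond is cut. The 3-aryl-3-aryloxy-2-silyloxypropanoic acid A4, activated as a mixed anhydride with a perfluorinated acid, would acylate an ortho carbon of its symmetric aryl ether and give the tetra-silylated flavanone A3.
- For it: both ortho carbons are identical, so the 6/8 question never arises and no oxygen has to be differentiated. On this point it is stronger than the chosen route, which spends a TBS/TIPS distinction and a selective desilylation. Both stereocenters are in place before closure.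
- Against it: the acylating medium is strongly acidic, which the prenyl alkene (protonation, attack on the acylium ion) and the aryl silyl ethers are unlikely to tolerate. The benzylic aryl ether at C2 can ionise or eliminate. The alpha-silyloxy mixed anhydride can epimerise C3 through a ketene. The carbon attacked is flanked by a bulky silyl ether. Making the hindered benzylic aryl ether of A4 stereospecifically is a problem of its own.
- Comparison: the chosen route stays near neutral throughout and reaches its precursor in fewer steps. In exchange it accepts the protecting-group differentiation.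

**Alternative 3: ortho-quinone methide annulation with an enol acetate.** The C3–C4 and O1–C2 bonds are cut. The salicylaldehyde A6, converted by an orthoester and a chiral phosphoric acid into an alkoxy-substituted ortho-quinone methide cation, would add across the (E)-enol acetate A7 and give the 2,3-trans 3-acetoxy-4-methoxyflavan A5 as C4 epimers.
- For it: it is the most convergent plan. It closes ring C in the key step and takes the trans relation directly from the alkene geometry with no inversion step. On ring-forming economy it is stronger than the chosen route.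
- Against it: C4 arrives as a benzylic methyl ether at the alcohol oxidation level and must be unmasked and oxidised next to the C3 oxygen and in the presence of the prenyl group. Enol acetates are weak partners for such cations. The cation is strongly stabilised by the 5,7-oxygens, which loosens its contact with the chiral counter-anion. Acid is needed both in the key step and for the final acetal removal.
- Comparison: the chosen route needs a separate ring closure, but C4 is a ketone from the start and no oxidation follows the key step.

Key step: step 7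

Remarks on the chemistry: flavanone numbering (O1, C2, C3, C4, C4a, C5 to C8, C8a) is used for all intermediates. The chiral acid proposed for step 7 is TRIP, that is 3,3'-bis(2,4,6-triisopropylphenyl)-1,1'-binaphthyl-2,2'-diyl hydrogen phosphate. The enantiomer used is defined as the one that delivers the (2R,3S) series. Compound 1 is sold as a monohydrate and is dried azeotropically before use.

## Route

Step 1
Reactants: 1 2,4,6-trihydroxyacetophenone
Product: 2 1-[2-hydroxy-4,6-bis(triisopropylsilyloxy)phenyl]ethanone
Conditions: iPr3SiCl (2.1 equiv), imidazole, DMF, 0 °C to rt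
Reagents that add atoms: triisopropylsilyl chloride, CC(C)[Si](Cl)(C(C)C)C(C)C
Why: Silylation of phenols; the para hydroxyl and one of the two equivalent ortho hydroxyls react, while the last ortho hydroxyl stays chelated to the acetyl oxygen and is shielded by the neighbouring acetyl group, so two equivalents should stop at the bis-ether.

Step 2
Reactants: 2 1-[2-hydroxy-4,6-bis(triisopropylsilyloxy)phenyl]ethanone, 3 3-methylbut-2-en-1-ol
Product: 4 1-[2-(3-methylbut-2-enyloxy)-4,6-bis(triisopropylsilyloxy)phenyl]ethanone
Conditions: PPh3, DIAD, THF, 0 °C to rt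
Reagents that add atoms: none
Why: Mitsunobu etherification of the chelated phenol with the primary allylic alcohol; the neutral conditions spare the aryl silyl ethers, and attack at the primary carbon gives the unrearranged prenyl ether.

Step 3
Reactants: 4 1-[2-(3-methylbut-2-enyloxy)-4,6-bis(triisopropylsilyloxy)phenyl]ethanone
Product: 6 1-[6-hydroxy-3-(3-methylbut-2-enyl)-2,4-bis(triisopropylsilyloxy)phenyl]ethanone, via ortho-dienone 5 (not isolated)
Conditions: PhNEt2, 190 °C, argon
Reagents that add atoms: none
Why: Aromatic Claisen rearrangement to the only free ortho carbon gives dienone 5, whose crowded 1,1-dimethylallyl group moves on by a Cope shift to the para carbon with normal prenyl connectivity before tautomerisation (para-Claisen–Cope sequence). The two consecutive [3,3] shifts dictate the position, so the prenyl group ends between the two TIPS ethers and the free hydroxyl, the future O1, lies beside a ring hydrogen.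

Step 4
Reactants: 6 1-[6-hydroxy-3-(3-methylbut-2-enyl)-2,4-bis(triisopropylsilyloxy)phenyl]ethanone
Product: 7 1-[6-(tert-butyldimethylsilyloxy)-3-(3-methylbut-2-enyl)-2,4-bis(triisopropylsilyloxy)phenyl]ethanone
Conditions: tBuMe2SiCl, imidazole, 4-(dimethylamino)pyridine (cat.), DMF, rt
Reagents that add atoms: tert-butyldimethylsilyl chloride, CC(C)(C)[Si](C)(C)Cl
Why: Silylation of the chelated phenol with the smaller TBS group marks the future O1 as the one silyl ether that can later be removed ahead of the two TIPS ethers, and removes the O–H that would otherwise trap the carbene intramolecularly.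

Step 5
Reactants: 7 1-[6-(tert-butyldimethylsilyloxy)-3-(3-methylbut-2-enyl)-2,4-bis(triisopropylsilyloxy)phenyl]ethanone
Product: 8 1-[6-(tert-butyldimethylsilyloxy)-3-(3-methylbut-2-enyl)-2,4-bis(triisopropylsilyloxy)phenyl]-4,4,4-trifluorobutane-1,3-dione
Conditions: LiN(SiMe3)2 (1.1 equiv), THF, −78 °C; CF3CO2CH2CF3 (1.2 equiv), −78 °C, 10 min; aq. NH4Cl
Reagents that add atoms: 2,2,2-trifluoroethyl trifluoroacetate, O=C(OCC(F)(F)F)C(F)(F)F
Why: Claisen-type trifluoroacetylation of the kinetic lithium enolate of the methyl ketone, the first half of a detrifluoroacetylative diazo transfer; short contact at −78 °C is chosen to keep the enolate from taking the neighbouring TBS group by O-to-O silyl transfer.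

Step 6
Reactants: 8 1-[6-(tert-butyldimethylsilyloxy)-3-(3-methylbut-2-enyl)-2,4-bis(triisopropylsilyloxy)phenyl]-4,4,4-trifluorobutane-1,3-dione
Product: 9 2-diazo-1-[6-(tert-butyldimethylsilyloxy)-3-(3-methylbut-2-enyl)-2,4-bis(triisopropylsilyloxy)phenyl]ethanone
Conditions: 4-AcNHC6H4SO2N3 (1.5 equiv), Et3N (1.5 equiv), H2O (1 equiv), MeCN, rt
Reagents that add atoms: 4-acetamidobenzenesulfonyl azide, CC(=O)Nc1ccc(cc1)S(=O)(=O)N=[N+]=[N-]
Why: Deacylative Regitz diazo transfer: the stabilised enolate of 8 adds to the sulfonyl azide and the adduct collapses with transfer of the trifluoroacetyl group to the sulfonamide nitrogen, giving the acceptor-only diazoketone without diazomethane.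

Step 7
Reactants: 9 2-diazo-1-[6-(tert-butyldimethylsilyloxy)-3-(3-methylbut-2-enyl)-2,4-bis(triisopropylsilyloxy)phenyl]ethanone, 10 4-methoxybenzyl alcohol, 11 vanillin acetate (4-acetoxy-3-methoxybenzaldehyde)
Product: 13 (2R,3S)-3-(4-acetoxy-3-methoxyphenyl)-1-[6-(tert-butyldimethylsilyloxy)-3-(3-methylbut-2-enyl)-2,4-bis(triisopropylsilyloxy)phenyl]-3-hydroxy-2-(4-methoxybenzyloxy)propan-1-one, via Z-enol 12 (not isolated)
Conditions: Rh2(OAc)4 (2 mol %), 3,3'-bis(2,4,6-triisopropylphenyl)-1,1'-binaphthyl-2,2'-diyl hydrogen phosphate (10 mol %, antipode chosen for (2R,3S)-13), 4 Å MS, CH2Cl2, −20 °C; 9 and 10 (1.3 equiv) added over 2 h to 11 (2 equiv)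
Reagents that add atoms: none
Why: Proposed new method: Rh2(OAc)4 converts 9 into an acceptor carbenoid at the future C3, the hydroxyl of 10 adds to it, and the resulting oxonium ylide (as its Z-enol 12) is intercepted by aldehyde 11, held on the chiral phosphoric acid, in an aldol-type addition that must outrun the 1,2-proton shift to the plain O–H insertion product; the closest known reaction type is the Rh2(OAc)4/chiral phosphoric acid three-component coupling of aryl diazoacetates with alcohols and imines or activated aldehydes through oxonium-ylide trapping, and what is new is the acceptor-only, doubly ortho-substituted aryl diazomethyl ketone combined with a simple aromatic aldehyde. No ring is closed; the C3–O and C2–C3 bonds form one after the other in one flask. C3 (R) and C2 (S) are both fixed in the hydrogen-bonded assembly in which the phosphoryl oxygen binds the enol O–H and the acidic P–OH binds the aldehyde: the Z-enol geometry (PMB-oxy cis to the enol hydroxyl) in this closed arrangement gives the syn relation, and the 2,4,6-triisopropylphenyl walls of the acid select the Re face of the aldehyde and one face of the enol. Syn selectivity is required because step 9 inverts C2. Chemoselectivity for intermolecular O–H capture rests on the silyl ethers beside the acyl group, which are weak and shielded oxygen donors, and on the distance of the prenyl alkene from the carbenoid. The aldol is favoured over the proton shift by the acetate on 11, which makes the aldehyde more electrophilic, by the excess of 11, by the low temperature and by slow addition of 9.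

Step 8
Reactants: 13 (2R,3S)-3-(4-acetoxy-3-methoxyphenyl)-1-[6-(tert-butyldimethylsilyloxy)-3-(3-methylbut-2-enyl)-2,4-bis(triisopropylsilyloxy)phenyl]-3-hydroxy-2-(4-methoxybenzyloxy)propan-1-one
Product: 14 (2R,3S)-3-(4-acetoxy-3-methoxyphenyl)-3-hydroxy-1-[6-hydroxy-3-(3-methylbut-2-enyl)-2,4-bis(triisopropylsilyloxy)phenyl]-2-(4-methoxybenzyloxy)propan-1-one
Conditions: KHF2 (2 equiv), MeOH/THF, 0 °C to rt
Reagents that add atoms: none
Why: Fluoride-induced cleavage of an aryl silyl ether; KHF2 in methanol removes phenolic TBS groups faster than phenolic TIPS groups and leaves aryl acetates alone. The TBS ether is also the least shielded of the three: the C7 TIPS ether sits next to the prenyl group and the C5 TIPS ether between prenyl and acyl.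

Step 9
Reactants: 14 (2R,3S)-3-(4-acetoxy-3-methoxyphenyl)-3-hydroxy-1-[6-hydroxy-3-(3-methylbut-2-enyl)-2,4-bis(triisopropylsilyloxy)phenyl]-2-(4-methoxybenzyloxy)propan-1-one
Product: 15 (2R,3R)-2-(4-acetoxy-3-methoxyphenyl)-3-(4-methoxybenzyloxy)-6-(3-methylbut-2-enyl)-5,7-bis(triisopropylsilyloxy)chroman-4-one
Conditions: PPh3, DIAD, THF, 0 °C
Reagents that add atoms: none
Why: Intramolecular Mitsunobu etherification: the ortho-acyl phenol is the acidic partner, the benzylic hydroxyl is activated by the phosphine/azodicarboxylate pair and displaced from the rear in a 6-exo-tet closure. C2 therefore inverts from S to R while C3 is untouched, giving the 2,3-trans ring; the acetate on ring B holds back ionisation of the benzylic centre.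

Step 10
Reactants: 15 (2R,3R)-2-(4-acetoxy-3-methoxyphenyl)-3-(4-methoxybenzyloxy)-6-(3-methylbut-2-enyl)-5,7-bis(triisopropylsilyloxy)chroman-4-one
Product: 16 (2R,3R)-2-(4-acetoxy-3-methoxyphenyl)-3-hydroxy-6-(3-methylbut-2-enyl)-5,7-bis(triisopropylsilyloxy)chroman-4-one
Conditions: DDQ (1.3 equiv), CH2Cl2/pH 7 buffer (10:1), 0 °C
Reagents that add atoms: none
Why: Oxidative cleavage of the PMB ether by hydride transfer to DDQ and hydrolysis of the resulting oxocarbenium ion; it is placed while both phenols next to the prenyl group are still silylated, because a free ortho-prenylphenol would be cyclised to a chromene by the same oxidant.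

Step 11
Reactants: 16 (2R,3R)-2-(4-acetoxy-3-methoxyphenyl)-3-hydroxy-6-(3-methylbut-2-enyl)-5,7-bis(triisopropylsilyloxy)chroman-4-one
Product: 17 (2R,3R)-2-(4-acetoxy-3-methoxyphenyl)-3,5,7-trihydroxy-6-(3-methylbut-2-enyl)chroman-4-one
Conditions: Bu4NF (2.5 equiv), AcOH (2.5 equiv), THF, 0 °C to rt, argon
Reagents that add atoms: none
Why: Fluoride cleavage of the two aryl TIPS ethers, both activated by the ring ketone; buffering with acetic acid keeps the medium near neutral so that the 3-hydroxychromanone is neither epimerised nor oxidised, and any acetate lost here is due to go in step 12 anyway.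

Step 12
Reactants: 17 (2R,3R)-2-(4-acetoxy-3-methoxyphenyl)-3,5,7-trihydroxy-6-(3-methylbut-2-enyl)chroman-4-one
Product: 18 (2R,3R)-3,5,7-trihydroxy-2-(4-hydroxy-3-methoxyphenyl)-6-(3-methylbut-2-enyl)chroman-4-one
Conditions: NH4OAc (excess), MeOH/H2O (4:1), rt, argon
Reagents that add atoms: none
Why: Mild transesterification of the aryl acetate in buffered aqueous methanol; near-neutral conditions under argon avoid base-induced ring opening through the ring B quinone methide (C2 epimerisation) and air oxidation to the flavonol.

## Compound list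

1 | 2,4,6-trihydroxyacetophenone | CC(=O)c1c(O)cc(O)cc1O | starting material
2 | 1-[2-hydroxy-4,6-bis(triisopropylsilyloxy)phenyl]ethanone | CC(=O)c1c(O)cc(O[Si](C(C)C)(C(C)C)C(C)C)cc1O[Si](C(C)C)(C(C)C)C(C)C | intermediate
3 | 3-methylbut-2-en-1-ol (prenol) | CC(C)=CCO | starting material
4 | 1-[2-(3-methylbut-2-enyloxy)-4,6-bis(triisopropylsilyloxy)phenyl]ethanone | CC(=O)c1c(OCC=C(C)C)cc(O[Si](C(C)C)(C(C)C)C(C)C)cc1O[Si](C(C)C)(C(C)C)C(C)C | intermediate
5 | 2-acetyl-6-(2-methylbut-3-en-2-yl)-3,5-bis(triisopropylsilyloxy)cyclohexa-2,4-dien-1-one (ortho-dienone, racemic at C6) | CC(=O)C1=C(O[Si](C(C)C)(C(C)C)C(C)C)C=C(O[Si](C(C)C)(C(C)C)C(C)C)C(C(C)(C)C=C)C1=O | intermediate (not isolated)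
6 | 1-[6-hydroxy-3-(3-methylbut-2-enyl)-2,4-bis(triisopropylsilyloxy)phenyl]ethanone | CC(=O)c1c(O)cc(O[Si](C(C)C)(C(C)C)C(C)C)c(CC=C(C)C)c1O[Si](C(C)C)(C(C)C)C(C)C | intermediate
7 | 1-[6-(tert-butyldimethylsilyloxy)-3-(3-methylbut-2-enyl)-2,4-bis(triisopropylsilyloxy)phenyl]ethanone | CC(=O)c1c(O[Si](C)(C)C(C)(C)C)cc(O[Si](C(C)C)(C(C)C)C(C)C)c(CC=C(C)C)c1O[Si](C(C)C)(C(C)C)C(C)C | intermediate
8 | 1-[6-(tert-butyldimethylsilyloxy)-3-(3-methylbut-2-enyl)-2,4-bis(triisopropylsilyloxy)phenyl]-4,4,4-trifluorobutane-1,3-dione | FC(F)(F)C(=O)CC(=O)c1c(O[Si](C)(C)C(C)(C)C)cc(O[Si](C(C)C)(C(C)C)C(C)C)c(CC=C(C)C)c1O[Si](C(C)C)(C(C)C)C(C)C | intermediate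
9 | 2-diazo-1-[6-(tert-butyldimethylsilyloxy)-3-(3-methylbut-2-enyl)-2,4-bis(triisopropylsilyloxy)phenyl]ethanone | [N-]=[N+]=CC(=O)c1c(O[Si](C)(C)C(C)(C)C)cc(O[Si](C(C)C)(C(C)C)C(C)C)c(CC=C(C)C)c1O[Si](C(C)C)(C(C)C)C(C)C | intermediate
10 | 4-methoxybenzyl alcohol | COc1ccc(CO)cc1 | starting material
11 | vanillin acetate (4-acetoxy-3-methoxybenzaldehyde) | CC(=O)Oc1ccc(C=O)cc1OC | starting material
12 | (Z)-1-[6-(tert-butyldimethylsilyloxy)-3-(3-methylbut-2-enyl)-2,4-bis(triisopropylsilyloxy)phenyl]-2-(4-methoxybenzyloxy)ethen-1-ol (enol form of the oxonium ylide) | O/C(=C\OCc1ccc(OC)cc1)c1c(O[Si](C)(C)C(C)(C)C)cc(O[Si](C(C)C)(C(C)C)C(C)C)c(CC=C(C)C)c1O[Si](C(C)C)(C(C)C)C(C)C | intermediate (not isolated)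
13 | (2R,3S)-3-(4-acetoxy-3-methoxyphenyl)-1-[6-(tert-butyldimethylsilyloxy)-3-(3-methylbut-2-enyl)-2,4-bis(triisopropylsilyloxy)phenyl]-3-hydroxy-2-(4-methoxybenzyloxy)propan-1-one | CC(=O)Oc1ccc([C@H](O)[C@@H](OCc2ccc(OC)cc2)C(=O)c2c(O[Si](C)(C)C(C)(C)C)cc(O[Si](C(C)C)(C(C)C)C(C)C)c(CC=C(C)C)c2O[Si](C(C)C)(C(C)C)C(C)C)cc1OC | intermediate
14 | (2R,3S)-3-(4-acetoxy-3-methoxyphenyl)-3-hydroxy-1-[6-hydroxy-3-(3-methylbut-2-enyl)-2,4-bis(triisopropylsilyloxy)phenyl]-2-(4-methoxybenzyloxy)propan-1-one | CC(=O)Oc1ccc([C@H](O)[C@@H](OCc2ccc(OC)cc2)C(=O)c2c(O)cc(O[Si](C(C)C)(C(C)C)C(C)C)c(CC=C(C)C)c2O[Si](C(C)C)(C(C)C)C(C)C)cc1OC | intermediate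
15 | (2R,3R)-2-(4-acetoxy-3-methoxyphenyl)-3-(4-methoxybenzyloxy)-6-(3-methylbut-2-enyl)-5,7-bis(triisopropylsilyloxy)chroman-4-one | CC(=O)Oc1ccc([C@H]2Oc3cc(O[Si](C(C)C)(C(C)C)C(C)C)c(CC=C(C)C)c(O[Si](C(C)C)(C(C)C)C(C)C)c3C(=O)[C@@H]2OCc2ccc(OC)cc2)cc1OC | intermediate
16 | (2R,3R)-2-(4-acetoxy-3-methoxyphenyl)-3-hydroxy-6-(3-methylbut-2-enyl)-5,7-bis(triisopropylsilyloxy)chroman-4-one | CC(=O)Oc1ccc([C@H]2Oc3cc(O[Si](C(C)C)(C(C)C)C(C)C)c(CC=C(C)C)c(O[Si](C(C)C)(C(C)C)C(C)C)c3C(=O)[C@@H]2O)cc1OC | intermediate
17 | (2R,3R)-2-(4-acetoxy-3-methoxyphenyl)-3,5,7-trihydroxy-6-(3-methylbut-2-enyl)chroman-4-one | CC(=O)Oc1ccc([C@H]2Oc3cc(O)c(CC=C(C)C)c(O)c3C(=O)[C@@H]2O)cc1OC | intermediate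
18 | (2R,3R)-3,5,7-trihydroxy-2-(4-hydroxy-3-methoxyphenyl)-6-(3-methylbut-2-enyl)chroman-4-one | COc1cc([C@H]2Oc3cc(O)c(CC=C(C)C)c(O)c3C(=O)[C@@H]2O)ccc1O | target

## Step count and least certain steps

Total: 12 steps. Longest linear sequence: 12 steps (1 to 18). Compounds 3, 10 and 11 enter as purchased.

**Step 7 (key step, proposed new method).** The most likely failure is collapse of the oxonium ylide by proton shift before the aldehyde is engaged, since an acceptor-only carbenoid gives a short-lived ylide and the enol is crowded by two ortho silyl ethers. Poor facial or syn/anti control within the crowded acid pocket and capture of the carbenoid by a flanking silyloxy oxygen are the other risks. The fallback uses known chemistry and splits the event in two. Starting from 9, Rh2(OAc)4-catalysed O–H insertion into 10 (the proton-shift pathway, now intended) gives 1-[6-(tert-butyldimethylsilyloxy)-3-(3-methylbut-2-enyl)-2,4-bis(triisopropylsilyloxy)phenyl]-2-(4-methoxybenzyloxy)ethanone F1. Its Z boron enolate, formed with diisopinocampheylboron triflate, (Ipc)2BOTf, and iPr2NEt at −78 °C, undergoes a syn aldol with 11; the reagent antipode is chosen for the (2R,3S) series. The fallback comes back to the route at 13.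

**Step 3 (Claisen–Cope).** The sequence may stop at the ortho stage if dienone 5 tautomerises to the reverse-prenylated phenol, the Cope shift into the position between two TIPS ethers may be slow, and the ether may lose the prenyl group thermally. The fallback reaches the ring A pattern by steric differentiation and sets out from 1. C-prenylation with 1-bromo-3-methylbut-2-ene and DBU gives 1-[2,4,6-trihydroxy-3-(3-methylbut-2-enyl)phenyl]ethanone F2. One equivalent of iPr3SiCl silylates the unchelated para hydroxyl to give 1-[2,6-dihydroxy-3-(3-methylbut-2-enyl)-4-(triisopropylsilyloxy)phenyl]ethanone F3. tBuMe2SiCl then takes the ortho hydroxyl remote from the prenyl group to give 1-[6-(tert-butyldimethylsilyloxy)-2-hydroxy-3-(3-methylbut-2-enyl)-4-(triisopropylsilyloxy)phenyl]ethanone F4. iPr3SiOTf with 2,6-lutidine silylates the last, hindered hydroxyl, and the fallback comes back at 7.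

**Step 8 (selective desilylation).** Discrimination between the TBS ether and the C7 TIPS ether may be insufficient, leading to over-desilylation. The fallback needs only that the doubly flanked C5 TIPS ether survives, and sets out from 13. Buffered Bu4NF/AcOH is used to remove both the TBS group and the C7 TIPS group, giving (2R,3S)-3-(4-acetoxy-3-methoxyphenyl)-1-[4,6-dihydroxy-3-(3-methylbut-2-enyl)-2-(triisopropylsilyloxy)phenyl]-3-hydroxy-2-(4-methoxybenzyloxy)propan-1-one F5. Mitsunobu closure, in which six-ring formation outpaces any intermolecular reaction of the C7 phenol, gives (2R,3R)-2-(4-acetoxy-3-methoxyphenyl)-7-hydroxy-3-(4-methoxybenzyloxy)-6-(3-methylbut-2-enyl)-5-(triisopropylsilyloxy)chroman-4-one F6. Re-silylation of the C7 phenol with iPr3SiCl and imidazole, needed before the DDQ step, brings the fallback back at 15.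

**Step 9 (Mitsunobu closure).** Partial ionisation of the activated benzylic centre would erode the inversion, and elimination toward the alpha-alkoxy enone would destroy both stereocenters. Ionisation is the less harmful of the two, because closure of a benzylic cation is biased toward trans by C3. The fallback relies on C3 and thermodynamics and sets out from 14. Any 2,3-cis product, (2S,3R)-2-(4-acetoxy-3-methoxyphenyl)-3-(4-methoxybenzyloxy)-6-(3-methylbut-2-enyl)-5,7-bis(triisopropylsilyloxy)chroman-4-one F7, is carried through the conditions of steps 10 to 12. These give in turn the cis 3-hydroxy compound (2S,3R)-2-(4-acetoxy-3-methoxyphenyl)-3-hydroxy-6-(3-methylbut-2-enyl)-5,7-bis(triisopropylsilyloxy)chroman-4-one F8, the cis triol (2S,3R)-2-(4-acetoxy-3-methoxyphenyl)-3,5,7-trihydroxy-6-(3-methylbut-2-enyl)chroman-4-one F9 and the C2 epimer of the target, (2S,3R)-3,5,7-trihydroxy-2-(4-hydroxy-3-methoxyphenyl)-6-(3-methylbut-2-enyl)chroman-4-one F10. Gentle warming of F10 in aqueous methanol with a trace of NaOAc opens and recloses ring C through the ring B quinone methide and should equilibrate C2 toward the more stable trans isomer without touching C3. The fallback comes back at 18.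

**Step 10 (PMB removal).** The oxidant may attack the doubly activated benzylic/allylic methylene of the prenyl group, or cleavage of a PMB ether deactivated by the adjacent ketone may be sluggish. The fallback replaces oxidation by chelation-assisted, non-oxidative cleavage and sets out from 15: MgBr2·OEt2 binds the C4 carbonyl and the C3 ether oxygen, and Me2S takes the benzyl group as a sulfonium salt. It comes back at 16 and makes no new compound (F0).

## Further compounds

F1 | step 7 | 1-[6-(tert-butyldimethylsilyloxy)-3-(3-methylbut-2-enyl)-2,4-bis(triisopropylsilyloxy)phenyl]-2-(4-methoxybenzyloxy)ethanone | COc1ccc(COCC(=O)c2c(O[Si](C)(C)C(C)(C)C)cc(O[Si](C(C)C)(C(C)C)C(C)C)c(CC=C(C)C)c2O[Si](C(C)C)(C(C)C)C(C)C)cc1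
F2 | step 3 | 1-[2,4,6-trihydroxy-3-(3-methylbut-2-enyl)phenyl]ethanone | CC(=O)c1c(O)cc(O)c(CC=C(C)C)c1O
F3 | step 3 | 1-[2,6-dihydroxy-3-(3-methylbut-2-enyl)-4-(triisopropylsilyloxy)phenyl]ethanone | CC(=O)c1c(O)cc(O[Si](C(C)C)(C(C)C)C(C)C)c(CC=C(C)C)c1O
F4 | step 3 | 1-[6-(tert-butyldimethylsilyloxy)-2-hydroxy-3-(3-methylbut-2-enyl)-4-(triisopropylsilyloxy)phenyl]ethanone | CC(=O)c1c(O[Si](C)(C)C(C)(C)C)cc(O[Si](C(C)C)(C(C)C)C(C)C)c(CC=C(C)C)c1O
F5 | step 8 | (2R,3S)-3-(4-acetoxy-3-methoxyphenyl)-1-[4,6-dihydroxy-3-(3-methylbut-2-enyl)-2-(triisopropylsilyloxy)phenyl]-3-hydroxy-2-(4-methoxybenzyloxy)propan-1-one | CC(=O)Oc1ccc([C@H](O)[C@@H](OCc2ccc(OC)cc2)C(=O)c2c(O)cc(O)c(CC=C(C)C)c2O[Si](C(C)C)(C(C)C)C(C)C)cc1OC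
F6 | step 8 | (2R,3R)-2-(4-acetoxy-3-methoxyphenyl)-7-hydroxy-3-(4-methoxybenzyloxy)-6-(3-methylbut-2-enyl)-5-(triisopropylsilyloxy)chroman-4-one | CC(=O)Oc1ccc([C@H]2Oc3cc(O)c(CC=C(C)C)c(O[Si](C(C)C)(C(C)C)C(C)C)c3C(=O)[C@@H]2OCc2ccc(OC)cc2)cc1OC
F7 | step 9 | (2S,3R)-2-(4-acetoxy-3-methoxyphenyl)-3-(4-methoxybenzyloxy)-6-(3-methylbut-2-enyl)-5,7-bis(triisopropylsilyloxy)chroman-4-one | CC(=O)Oc1ccc([C@@H]2Oc3cc(O[Si](C(C)C)(C(C)C)C(C)C)c(CC=C(C)C)c(O[Si](C(C)C)(C(C)C)C(C)C)c3C(=O)[C@@H]2OCc2ccc(OC)cc2)cc1OC
F8 | step 9 | (2S,3R)-2-(4-acetoxy-3-methoxyphenyl)-3-hydroxy-6-(3-methylbut-2-enyl)-5,7-bis(triisopropylsilyloxy)chroman-4-one | CC(=O)Oc1ccc([C@@H]2Oc3cc(O[Si](C(C)C)(C(C)C)C(C)C)c(CC=C(C)C)c(O[Si](C(C)C)(C(C)C)C(C)C)c3C(=O)[C@@H]2O)cc1OC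
F9 | step 9 | (2S,3R)-2-(4-acetoxy-3-methoxyphenyl)-3,5,7-trihydroxy-6-(3-methylbut-2-enyl)chroman-4-one | CC(=O)Oc1ccc([C@@H]2Oc3cc(O)c(CC=C(C)C)c(O)c3C(=O)[C@@H]2O)cc1OC
F10 | step 9 | (2S,3R)-3,5,7-trihydroxy-2-(4-hydroxy-3-methoxyphenyl)-6-(3-methylbut-2-enyl)chroman-4-one | COc1cc([C@@H]2Oc3cc(O)c(CC=C(C)C)c(O)c3C(=O)[C@@H]2O)ccc1O
F0 | step 10 | none | none
A1 | alternative 1 | 2,3-trans-3,4-epoxyflavan with methoxymethyl ethers at O5, O7 and O4' and prenyl at C6 | COc1cc([C@H]2Oc3cc(OCOC)c(CC=C(C)C)c(OCOC)c3[C@@H]3O[C@H]23)ccc1OCOC
A2 | alternative 1 | 2-aryl-2H-chromene with C2 disposed as in the target, methoxymethyl ethers at O5, O7 and O4', prenyl at C6 | COc1cc([C@H]2Oc3cc(OCOC)c(CC=C(C)C)c(OCOC)c3C=C2)ccc1OCOC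
A3 | alternative 2 | 3,5,7,4'-tetra-O-TBS derivative of the target | COc1cc([C@H]2Oc3cc(O[Si](C)(C)C(C)(C)C)c(CC=C(C)C)c(O[Si](C)(C)C(C)(C)C)c3C(=O)[C@@H]2O[Si](C)(C)C(C)(C)C)ccc1O[Si](C)(C)C(C)(C)C
A4 | alternative 2 | (2R,3R)-3-[3,5-bis(tert-butyldimethylsilyloxy)-4-(3-methylbut-2-enyl)phenoxy]-2-(tert-butyldimethylsilyloxy)-3-[4-(tert-butyldimethylsilyloxy)-3-methoxyphenyl]propanoic acid | COc1cc([C@@H](Oc2cc(O[Si](C)(C)C(C)(C)C)c(CC=C(C)C)c(O[Si](C)(C)C(C)(C)C)c2)[C@@H](O[Si](C)(C)C(C)(C)C)C(O)=O)ccc1O[Si](C)(C)C(C)(C)C
A5 | alternative 3 | 2,3-trans-3-acetoxy-4-methoxyflavan (C4 epimers) with methoxymethyl ethers at O5, O7 and O4' and prenyl at C6 | COc1cc([C@H]2Oc3cc(OCOC)c(CC=C(C)C)c(OCOC)c3C(OC)[C@@H]2OC(C)=O)ccc1OCOC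
A6 | alternative 3 | 2-hydroxy-4,6-bis(methoxymethoxy)-5-(3-methylbut-2-enyl)benzaldehyde | O=Cc1c(O)cc(OCOC)c(CC=C(C)C)c1OCOC
A7 | alternative 3 | (E)-2-[3-methoxy-4-(methoxymethoxy)phenyl]vinyl acetate | CC(=O)O/C=C/c1ccc(OCOC)c(OC)c1
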